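In 5.0 min of stirring, gas must cross from the gas phase before substrate can use it.

    2 dissolved gas → self-condensation product (k1 = 0.0738 L mol⁻¹ s⁻¹)
    gas phase ⇌ dissolved gas, rate k2*(csat - [dissolved gas]) (k2 = 0.0677 s⁻¹, csat = 2.6 mM)
    substrate + dissolved gas → target (k3 = 30.4 L mol⁻¹ s⁻¹)
    substrate + target ⇌ idle adduct, settled at all times (K4 = 200 L mol⁻¹)
    substrate → side product (k5 = 0.00543 s⁻¹)

| setting | Saturday's | Friday's | Thursday's | Wednesday's | Tuesday's |
|---|---|---|---|---|---|
| substrate | 0.020 M | 0.060 M | 0.20 M | 0.60 M | 2.0 M |
| gas phase | 2.6 mM (held) | 2.6 mM (held) | 2.6 mM (held) | 2.6 mM (held) | 2.6 mM (held) |
| time | 5.0 min | 5.0 min | 5.0 min | 5.0 min | 5.0 min |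

- a species is counted by the substrate in it: one idle adduct counts as two
- amounts and yields of target count idle adduct too
- where a step has two of a species, its rate is k times that concentration squared, and two are used at each turn
- at the start none of the gas is dissolved
- in an amount of target, one idle adduct counts as one target
- the concentration of target that is asked is that of its free form alone
- "hardly changes" means that all values lie within two and a half points (for a concentration: within two and a half percent of the largest)
- run time (Saturday's): 5.0 min

* [target] (only what is free in solution) at the end for Saturday's, Friday's, Thursday's, Wednesday's, Tuesday's, in this order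
* how the row runs (rises all the way / hardly changes / rises, then falls / falls, then rises / falls all the way)

- The ladder starts with the parking step, which is kept at balance. Parked target over free target equals 200 L mol⁻¹ times the substrate standing. Taken at the charge of Thursday's flask, that product is 40.0, and it falls as substrate is used.
- Next comes capture. In Thursday's flask at the start, dissolved gas has a half-life of 0.114 s against substrate.
- Transfer follows, with a half-time of 10.2 s, so capture in Thursday's flask starts faster than transfer. At that start, gas is caught about as soon as it arrives, and transfer is the rate-limiting step for target in Thursday's flask.
- Substrate passes into side product with a half-life of 2.13 min. That is slower than transfer but shorter than the run, so side product competes within the run.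
- Self-condensation comes last. At saturation its first half-life is 43.4 min, longer than the run.
- Now write the balance of the gas. It enters at 0.0677 s⁻¹ times (saturation minus what is dissolved), and none is dissolved at the start, so entry is at most 0.0677 s⁻¹ times 2.6 mM.
- Multiply that entry by the run time and divide by the charge. This gives the transfer ceiling, the largest fraction of the charge that gas can turn into target in the run: 26.4% for Thursday's flask.
- My reckoning gives a ceiling of 8.80% for Wednesday's flask. For Saturday's flask it gives 264%, more than the charge, so there substrate is the limiting reagent.
- My reckoning stops here. The free form needs the substrate left at the end, and I have no hand figure for that.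
- The forecast gives 0.0155 M, 0.032 M, 0.021 M, 0.0035 M and 7.600 × 10⁻⁴ M, a row that rises, then falls. Its grounds include that “the substrate left over locks target into the idle adduct”.
- The simulation gives 0.0152 M, 0.0297 M, 0.0202 M, 0.00352 M and 7.61 × 10⁻⁴ M, a row that rises, then falls.
- At the end, Thursday's flask holds target, parked form counted, at 24.4% of its charge, below the ceiling of 26.4%, while side product stands at 57.7%. Wednesday's flask holds 8.68% against its ceiling of 8.80%, with idle adduct at 16.2% of the charge, each counted as two substrate, and free target at 0.587% of the charge.

The numbers of this flask stand for no real mixture; the flask was simulated.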